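Ring A of uliginosin B hides two simple pieces. Numbering its carbons C1 (isobutyryl-bearing), C2 and C4 (enol carbons), C3 (bridge-bearing), C5 (CMe2) and C6 (ketone), the C5–C6–C1 segment plus the isobutyryl side chain is the nine-carbon skeleton of 2,6-dimethylheptane-3,5-dione, while C2–C3–C4 and the bridge CH2 form an arylmethylmalonyl unit. Cutting the ring A bonds C4–C5 and C1–C2 therefore leads to the diketone's bis(trimethylsilyl) dienol ether and a malonyl dichloride that already carries the chromene (rings B and C) with its phenols masked as esters. One Lewis acid-mediated [3+3] double C-acylation creates quaternary C5 and closes ring A; ester methanolysis then delivers the target.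

Key step: step 11

Remark: locants C1 to C6 that are said to belong to ring A follow the numbering of the overview. Locants inside compound names or attached to the word chromene follow 2H-chromene numbering (O1, C2 carrying the two methyl groups, bridge at C6, ketone at C8). The Z enol ether geometry drawn for 2, 3 and 18 is the expected one and has no bearing on the outcome. The target has no stereocentre.

Step 1
Reactants: 1 2,6-dimethylheptane-3,5-dione
Product: 2 (4Z)-2,6-dimethyl-5-(trimethylsilyloxy)hept-4-en-3-one
Conditions: Me3SiCl (1.5 equiv), Et3N (1.6 equiv), toluene, rt; filtration under argon, concentration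
Reagents that add atoms: chlorotrimethylsilane, C[Si](C)(C)Cl
Why: Silyl enol ether formation by O-silylation of the enolised β-diketone, the chelated enol giving the Z enol ether and the symmetry of 1 removing any regiochemical question.

Step 2
Reactants: 2 (4Z)-2,6-dimethyl-5-(trimethylsilyloxy)hept-4-en-3-one
Product: 3 (4Z)-2,6-dimethyl-3,5-bis(trimethylsilyloxy)hepta-2,4-diene
Conditions: LiN(iPr)2 (commercial solution, 1.2 equiv), THF, −78 °C; Me3SiCl (1.3 equiv), −78 °C to rt; pentane, filtration, Kugelrohr distillation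
Reagents that add atoms: chlorotrimethylsilane, C[Si](C)(C)Cl
Why: Kinetic deprotonation of the isopropyl methine next to the ketone and O-silylation of the cross-conjugated dienolate is the standard second stage of the two-stage preparation of 1,3-bis(silyloxy)-1,3-dienes from 1,3-diketones, and no stereocentre is formed.

Step 3
Reactants: 4 phloroglucinol
Product: 5 2-methyl-1-(2,4,6-trihydroxyphenyl)propan-1-one
Conditions: 2-methylpropanoyl chloride (1.0 equiv), AlCl3 (3 equiv), CH2Cl2–MeNO2, 0 °C to 40 °C; ice, 1 M HCl
Reagents that add atoms: 2-methylpropanoyl chloride, CC(C)C(Cl)=O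
Why: Friedel–Crafts acylation of the electron-rich arene, which should stop at the mono-ketone because the AlCl3-complexed aryl ketone is deactivated.

Step 4
Reactants: 5 2-methyl-1-(2,4,6-trihydroxyphenyl)propan-1-one
Product: 6 3,5-dihydroxy-4-(2-methylpropanoyl)phenyl 2,2-dimethylpropanoate
Conditions: pivaloyl chloride (1.0 equiv), Et3N (1.05 equiv), THF, −20 °C to 0 °C
Reagents that add atoms: pivaloyl chloride, CC(C)(C)C(Cl)=O
Why: Selective O-acylation of the hydroxyl para to the ketone, the most acidic one and the only one not flanked by the acyl group, installs a robust ester that blocks this oxygen so that the pyran of step 5 can only close onto an oxygen ortho to the ketone.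

Step 5
Reactants: 6 3,5-dihydroxy-4-(2-methylpropanoyl)phenyl 2,2-dimethylpropanoate; 7 3-methylbut-2-enal
Product: 8 7-hydroxy-2,2-dimethyl-8-(2-methylpropanoyl)-2H-chromen-5-yl 2,2-dimethylpropanoate
Conditions: 7 (1.5 equiv), ethylenediammonium diacetate (20 mol%), toluene, reflux
Reagents that add atoms: none
Why: Amine-catalysed chromene annulation (Knoevenagel-type condensation of the enal at the ring CH, then oxa-6π electrocyclisation of the resulting ortho-quinone methide), in which the two free hydroxyls of 6 are equivalent and both ortho to the ketone, so that only the 8-acyl chromene can form.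

Step 6
Reactants: 8 7-hydroxy-2,2-dimethyl-8-(2-methylpropanoyl)-2H-chromen-5-yl 2,2-dimethylpropanoate
Product: 9 6-[(dimethylamino)methyl]-7-hydroxy-2,2-dimethyl-8-(2-methylpropanoyl)-2H-chromen-5-yl 2,2-dimethylpropanoate
Conditions: N,N-dimethylmethyleneiminium iodide (1.2 equiv), Et3N (1.2 equiv), CH2Cl2, rt
Reagents that add atoms: N,N-dimethylmethyleneiminium iodide (Eschenmoser's salt), C=[N+](C)C.[I-]
Why: Mannich aminomethylation of the phenol at the only free aromatic position, chromene C6, which is ortho to the 7-hydroxyl and para to the pyran oxygen.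

Step 7
Reactants: 9 6-[(dimethylamino)methyl]-7-hydroxy-2,2-dimethyl-8-(2-methylpropanoyl)-2H-chromen-5-yl 2,2-dimethylpropanoate; 10 di-tert-butyl malonate
Product: 13 di-tert-butyl 2-{[7-hydroxy-2,2-dimethyl-8-(2-methylpropanoyl)-5-(2,2-dimethylpropanoyloxy)-2H-chromen-6-yl]methyl}propanedioate, via trimethylammonium iodide 11 (not isolated), via ortho-quinone methide 12 (not isolated)
Conditions: MeI (1.1 equiv), acetone, rt, volatiles removed; NaCH(CO2tBu)2 (3 equiv, from 10 and NaH), THF, 0 °C to rt; cold 0.5 M HCl
Reagents that add atoms: none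
Why: N-Methylation turns the amine into a leaving group, the phenoxide expels trimethylamine to give ortho-quinone methide 12, and conjugate (Michael) addition of the malonate anion to the exocyclic methylene restores the arene, while the bulky tert-butyl esters resist lactonisation onto the neighbouring phenoxide.

Step 8
Reactants: 13 di-tert-butyl 2-{[7-hydroxy-2,2-dimethyl-8-(2-methylpropanoyl)-5-(2,2-dimethylpropanoyloxy)-2H-chromen-6-yl]methyl}propanedioate
Product: 14 di-tert-butyl 2-{[7-acetoxy-2,2-dimethyl-8-(2-methylpropanoyl)-5-(2,2-dimethylpropanoyloxy)-2H-chromen-6-yl]methyl}propanedioate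
Conditions: Ac2O (3 equiv), pyridine, DMAP (cat.), 0 °C to rt
Reagents that add atoms: acetic anhydride, CC(=O)OC(C)=O
Why: DMAP-catalysed acetylation of the chelated 7-hydroxyl masks the last oxygen that could lactonise onto the acid chloride made in step 10.

Step 9
Reactants: 14 di-tert-butyl 2-{[7-acetoxy-2,2-dimethyl-8-(2-methylpropanoyl)-5-(2,2-dimethylpropanoyloxy)-2H-chromen-6-yl]methyl}propanedioate
Product: 16 2-{[7-acetoxy-2,2-dimethyl-8-(2-methylpropanoyl)-5-(2,2-dimethylpropanoyloxy)-2H-chromen-6-yl]methyl}propanedioic acid, via bis(trimethylsilyl) ester 15 (not isolated)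
Conditions: Me3SiOTf (3 equiv), 2,6-lutidine (4 equiv), CH2Cl2, 0 °C to rt; aq. citric acid (pH 3), extraction below 30 °C
Reagents that add atoms: none
Why: Silyl triflate-mediated cleavage of the tert-butyl esters (carbonyl silylation, loss of 2-methylpropene, hydrolysis of the silyl esters on work-up) under lutidine-buffered aprotic conditions that should leave the aryl esters and the acid-sensitive chromene olefin untouched.

Step 10
Reactants: 16 2-{[7-acetoxy-2,2-dimethyl-8-(2-methylpropanoyl)-5-(2,2-dimethylpropanoyloxy)-2H-chromen-6-yl]methyl}propanedioic acid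
Product: 17 2-{[7-acetoxy-2,2-dimethyl-8-(2-methylpropanoyl)-5-(2,2-dimethylpropanoyloxy)-2H-chromen-6-yl]methyl}propanedioyl dichloride
Conditions: (COCl)2 (2.5 equiv), DMF (cat.), CH2Cl2, 0 °C to rt; volatiles removed, toluene azeotrope, used crude
Reagents that add atoms: oxalyl chloride, O=C(Cl)C(Cl)=O
Why: Acid chloride formation through the catalytic Vilsmeier chloroiminium reagent, run without added base so that the enolisable malonyl dichloride is not converted into a chlorocarbonylketene.

Step 11
Reactants: 17 2-{[7-acetoxy-2,2-dimethyl-8-(2-methylpropanoyl)-5-(2,2-dimethylpropanoyloxy)-2H-chromen-6-yl]methyl}propanedioyl dichloride; 3 (4Z)-2,6-dimethyl-3,5-bis(trimethylsilyloxy)hepta-2,4-diene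
Product: 19 7-acetoxy-6-{[2,6-dihydroxy-3,3-dimethyl-5-(2-methylpropanoyl)-4-oxocyclohexa-1,5-dien-1-yl]methyl}-2,2-dimethyl-8-(2-methylpropanoyl)-2H-chromen-5-yl 2,2-dimethylpropanoate, via open-chain keto acid chloride 18 (not isolated)
Conditions: 3 (1.3 equiv), Me3SiOTf (0.3 equiv), CH2Cl2 (0.02 M), −78 °C to rt, 14 h; aq. NH4Cl
Reagents that add atoms: none
Why: Proposed new method: Me3SiOTf activates one acyl chloride of 17, which is attacked by the electron-rich tetrasubstituted isopropylidene terminus of diene 3 in a Mukaiyama-type C-acylation that creates the quaternary carbon C5 of ring A (ring A bond C4–C5) and releases Me3SiCl to give 18; the surviving silyl enol ether then adds through its central carbon, C1 of ring A, to the second acyl chloride (ring A bond C1–C2) in a 6-exo-trig addition–elimination that closes carbocyclic ring A, and the product enolises to the doubly hydrogen-bonded trione tautomer. The closest known reactions are the terminal C-acylation of 1,3-bis(silyloxy)-1,3-dienes by acid chlorides and their Me3SiOTf-mediated cyclisations with 1,2- and 1,3-dielectrophiles, which have not been shown for a fully substituted diene terminus or for carbocycle formation with a malonyl dichloride. No stereocentre is formed, since the enolisable malonyl centre of 18 (C3 of ring A) becomes sp2 in 19. The step needs C-acylation rather than O-acylation twice: the diene terminus is the most nucleophilic carbon, and should the central carbon react first the same ring results because the two bonds can form in either order. Closure through the oxygen on C6 of ring A would give an enol lactone that cannot aromatise to a 2-pyranone because C5 of ring A is quaternary, so it remains an acyl donor under the Lewis acid and can drain to the thermodynamically favoured triketone. The electron-withdrawing pivalate, acetate and ketone keep the chromene olefin from competing as a nucleophile, the symmetry of the diketone makes the choice of isobutyryl end irrelevant, and the non-basic conditions leave the acidic malonyl C–H untouched.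

Step 12
Reactants: 19 7-acetoxy-6-{[2,6-dihydroxy-3,3-dimethyl-5-(2-methylpropanoyl)-4-oxocyclohexa-1,5-dien-1-yl]methyl}-2,2-dimethyl-8-(2-methylpropanoyl)-2H-chromen-5-yl 2,2-dimethylpropanoate
Product: 20 uliginosin B
Conditions: K2CO3 (5 equiv), MeOH, 0 °C to rt, warmed to 40 °C if the pivalate is slow; 1 M HCl
Reagents that add atoms: none
Why: Base-catalysed transesterification (methanolysis) of the two aryl esters, both activated as esters of acidic acylphenols, under conditions to which the enolised triketone, the methylene bridge and the chromene should be inert.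

Compound list
1 | 2,6-dimethylheptane-3,5-dione | CC(C)C(=O)CC(=O)C(C)C | starting material
2 | (4Z)-2,6-dimethyl-5-(trimethylsilyloxy)hept-4-en-3-one | CC(C)C(=O)/C=C(\O[Si](C)(C)C)C(C)C | intermediate
3 | (4Z)-2,6-dimethyl-3,5-bis(trimethylsilyloxy)hepta-2,4-diene | CC(C)/C(O[Si](C)(C)C)=C/C(O[Si](C)(C)C)=C(C)C | intermediate
4 | phloroglucinol (benzene-1,3,5-triol) | Oc1cc(O)cc(O)c1 | starting material
5 | 2-methyl-1-(2,4,6-trihydroxyphenyl)propan-1-one | CC(C)C(=O)c1c(O)cc(O)cc1O | intermediate
6 | 3,5-dihydroxy-4-(2-methylpropanoyl)phenyl 2,2-dimethylpropanoate | CC(C)C(=O)c1c(O)cc(OC(=O)C(C)(C)C)cc1O | intermediate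
7 | 3-methylbut-2-enal | CC(C)=CC=O | starting material
8 | 7-hydroxy-2,2-dimethyl-8-(2-methylpropanoyl)-2H-chromen-5-yl 2,2-dimethylpropanoate | CC1(C)C=Cc2c(OC(=O)C(C)(C)C)cc(O)c(C(=O)C(C)C)c2O1 | intermediate
9 | 6-[(dimethylamino)methyl]-7-hydroxy-2,2-dimethyl-8-(2-methylpropanoyl)-2H-chromen-5-yl 2,2-dimethylpropanoate | CC1(C)C=Cc2c(OC(=O)C(C)(C)C)c(CN(C)C)c(O)c(C(=O)C(C)C)c2O1 | intermediate
10 | di-tert-butyl malonate | CC(C)(C)OC(=O)CC(=O)OC(C)(C)C | starting material
11 | {[7-hydroxy-2,2-dimethyl-8-(2-methylpropanoyl)-5-(2,2-dimethylpropanoyloxy)-2H-chromen-6-yl]methyl}trimethylammonium iodide | CC1(C)C=Cc2c(OC(=O)C(C)(C)C)c(C[N+](C)(C)C)c(O)c(C(=O)C(C)C)c2O1.[I-] | intermediate (not isolated)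
12 | 2,2-dimethyl-6-methylidene-8-(2-methylpropanoyl)-7-oxo-6,7-dihydro-2H-chromen-5-yl 2,2-dimethylpropanoate (ortho-quinone methide) | CC1(C)C=CC2=C(OC(=O)C(C)(C)C)C(=C)C(=O)C(C(=O)C(C)C)=C2O1 | intermediate (not isolated)
13 | di-tert-butyl 2-{[7-hydroxy-2,2-dimethyl-8-(2-methylpropanoyl)-5-(2,2-dimethylpropanoyloxy)-2H-chromen-6-yl]methyl}propanedioate | CC1(C)C=Cc2c(OC(=O)C(C)(C)C)c(CC(C(=O)OC(C)(C)C)C(=O)OC(C)(C)C)c(O)c(C(=O)C(C)C)c2O1 | intermediate
14 | di-tert-butyl 2-{[7-acetoxy-2,2-dimethyl-8-(2-methylpropanoyl)-5-(2,2-dimethylpropanoyloxy)-2H-chromen-6-yl]methyl}propanedioate | CC1(C)C=Cc2c(OC(=O)C(C)(C)C)c(CC(C(=O)OC(C)(C)C)C(=O)OC(C)(C)C)c(OC(C)=O)c(C(=O)C(C)C)c2O1 | intermediate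
15 | bis(trimethylsilyl) 2-{[7-acetoxy-2,2-dimethyl-8-(2-methylpropanoyl)-5-(2,2-dimethylpropanoyloxy)-2H-chromen-6-yl]methyl}propanedioate | CC1(C)C=Cc2c(OC(=O)C(C)(C)C)c(CC(C(=O)O[Si](C)(C)C)C(=O)O[Si](C)(C)C)c(OC(C)=O)c(C(=O)C(C)C)c2O1 | intermediate (not isolated)
16 | 2-{[7-acetoxy-2,2-dimethyl-8-(2-methylpropanoyl)-5-(2,2-dimethylpropanoyloxy)-2H-chromen-6-yl]methyl}propanedioic acid | CC1(C)C=Cc2c(OC(=O)C(C)(C)C)c(CC(C(=O)O)C(=O)O)c(OC(C)=O)c(C(=O)C(C)C)c2O1 | intermediate
17 | 2-{[7-acetoxy-2,2-dimethyl-8-(2-methylpropanoyl)-5-(2,2-dimethylpropanoyloxy)-2H-chromen-6-yl]methyl}propanedioyl dichloride | CC1(C)C=Cc2c(OC(=O)C(C)(C)C)c(CC(C(Cl)=O)C(Cl)=O)c(OC(C)=O)c(C(=O)C(C)C)c2O1 | intermediate (key-step precursor)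
18 | (6Z)-2-{[7-acetoxy-2,2-dimethyl-8-(2-methylpropanoyl)-5-(2,2-dimethylpropanoyloxy)-2H-chromen-6-yl]methyl}-4,4,8-trimethyl-3,5-dioxo-7-(trimethylsilyloxy)non-6-enoyl chloride, racemic at the malonyl carbon | CC(C)/C(O[Si](C)(C)C)=C/C(=O)C(C)(C)C(=O)C(Cc1c(OC(=O)C(C)(C)C)c2C=CC(C)(C)Oc2c(C(=O)C(C)C)c1OC(C)=O)C(Cl)=O | intermediate (not isolated)
19 | uliginosin B 7-O-acetate 5-O-pivalate: 7-acetoxy-6-{[2,6-dihydroxy-3,3-dimethyl-5-(2-methylpropanoyl)-4-oxocyclohexa-1,5-dien-1-yl]methyl}-2,2-dimethyl-8-(2-methylpropanoyl)-2H-chromen-5-yl 2,2-dimethylpropanoate | CC(C)C(=O)C1=C(O)C(Cc2c(OC(=O)C(C)(C)C)c3C=CC(C)(C)Oc3c(C(=O)C(C)C)c2OC(C)=O)=C(O)C(C)(C)C1=O | intermediate (key-step product)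
20 | uliginosin B | CC(C)C(=O)C1=C(O)C(Cc2c(O)c3c(c(C(=O)C(C)C)c2O)OC(C)(C)C=C3)=C(O)C(C)(C)C1=O | target

Total step count: 12. Longest linear sequence: 10 steps (steps 3 to 12, from phloroglucinol 4); the diene branch (steps 1 and 2) joins at step 11.

Steps most likely to fail

1. Step 11 (proposed new method). The hindered isopropylidene terminus may react too slowly, or either acylation may take place at oxygen instead of carbon, so that enol esters, the oxygen-closed lactone or oligomers form in place of ring A. The fallback uses known chemistry and sets out from 5 and 9. Twofold C-methylation of 5 (MeI, NaOMe, MeOH) dearomatises it to isobutyrylfilicinic acid F1. Warming F1 with Mannich base 9 in dioxane lets the acidic triketone protonate the amine; the ortho-quinone methide that forms is trapped at the free ring carbon of F1 to give uliginosin B 5-O-pivalate F2. Methanolysis under the conditions of step 12 brings the route back at 20.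

2. Step 5. The pivalate-bearing ring may be too weakly nucleophilic toward the iminium ion, a second annulation may consume the remaining hydroxyl, or the amine catalyst may be lost by slow acyl transfer from the ester. The fallback sets out from 6, whose two hydroxyls are equivalent. O-Alkylation with 3-chloro-3-methylbut-1-yne (DBU, CuCl2 cat., MeCN, 0 °C) gives the aryl 1,1-dimethylpropargyl ether F3. Heating F3 in N,N-diethylaniline at about 140 °C triggers the aromatic propargyl Claisen rearrangement, 1,5-hydrogen shift and oxa-6π ring closure, which returns to the route at 8.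

3. Step 7. Methylation may occur at the phenolic oxygen instead of nitrogen, the ortho-quinone methide may self-condense, the malonate may be benzylated twice, or the phenoxide may close onto a tert-butyl ester. The fallback sets out from 9 and replaces conjugate addition by a classical malonic ester alkylation. Acetylation of the phenol (Ac2O, pyridine) gives the 7-O-acetyl Mannich base F4. Ethyl chloroformate (CH2Cl2, 0 °C to rt) cleaves the benzylic C–N bond in a von Braun-type dealkylation to give the benzylic chloride F5. Displacement with the sodium salt of 10 (THF, 0 °C) returns to the route at 14.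

Further compounds
F1 | step 11 | isobutyrylfilicinic acid, 3,5-dihydroxy-4,4-dimethyl-2-(2-methylpropanoyl)cyclohexa-2,5-dien-1-one | CC(C)C(=O)C1=C(O)C=C(O)C(C)(C)C1=O
F2 | step 11 | uliginosin B 5-O-pivalate | CC(C)C(=O)C1=C(O)C(Cc2c(OC(=O)C(C)(C)C)c3C=CC(C)(C)Oc3c(C(=O)C(C)C)c2O)=C(O)C(C)(C)C1=O
F3 | step 5 | 3-hydroxy-4-(2-methylpropanoyl)-5-[(2-methylbut-3-yn-2-yl)oxy]phenyl 2,2-dimethylpropanoate | CC(C)C(=O)c1c(O)cc(OC(=O)C(C)(C)C)cc1OC(C)(C)C#C
F4 | step 7 | 7-acetoxy-6-[(dimethylamino)methyl]-2,2-dimethyl-8-(2-methylpropanoyl)-2H-chromen-5-yl 2,2-dimethylpropanoate | CC1(C)C=Cc2c(OC(=O)C(C)(C)C)c(CN(C)C)c(OC(C)=O)c(C(=O)C(C)C)c2O1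
F5 | step 7 | 7-acetoxy-6-(chloromethyl)-2,2-dimethyl-8-(2-methylpropanoyl)-2H-chromen-5-yl 2,2-dimethylpropanoate | CC1(C)C=Cc2c(OC(=O)C(C)(C)C)c(CCl)c(OC(C)=O)c(C(=O)C(C)C)c2O1
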